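Sunday's flask at 25 °C held 4.0% of target at 5.00 min, which I turned into the pace per enzyme, the turnover frequency: target made, divided by the enzyme charged and by the time, here 160 min⁻¹, a reading that carries the scatter of its run.

Sunday's run (percent of the substrate charged)

| time / min | target / % | substrate / % |
|---|---|---|
| 0.667 | 1.2 | 99.2 |
| 2.00 | 1.4 | 97.6 |
| 3.00 | 2.4 | 96.8 |
| 5.00 | 4.0 | 96.1 |

(standard deviation of a reading: 0.3 percentage points)

| flask | substrate | free enzyme | temperature | remark | time |
|---|---|---|---|---|---|
| Sunday's | 20 mM | 1 µM | 25 °C | run made earlier |  |
| blue | 10 mM | 1.0 µM |  | at 50 °C until 8.0 min, from then on at 0 °C | 25 min |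
| grey | 10 mM | 1.0 µM | 25 °C |  | 25 min |
| violet | 10 mM | 1.0 µM | 0 °C |  | 25 min |
| teal | 10 mM | 1.0 µM | 50 °C |  | 25 min |

- the earlier runs do not show what temperature does; that part of a forecast is a guess

1. the flask with the highest amount of target, in percent of the substrate charged ("all alike" if they lie within 1.5 percentage points) (blue / grey / violet / teal / all alike)
2. final target, as a percentage of the substrate charged, in blue
3. final target, as a percentage of the substrate charged, in grey
4. final target, as a percentage of the substrate charged, in violet
5. final target, as a percentage of the substrate charged, in teal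

Each flask held substrate and free enzyme at the start, and I expected target to grow in each as the enzyme worked. I froze the pace for grey, which shares Sunday's temperature, and so reckoned that its 1.0 µM of free enzyme would turn 40.0% of its 10 mM of substrate into target by 25 min, though Sunday's flask had a different charge of substrate and the pace might not carry over. I told whoever came next to leave each flask closed at its own temperature and to leave blue's change at 8.0 min as set, since the earlier runs did not show what temperature does.

The forecast differed from my reckoning: it gave grey 24%, lower than mine, with blue at 35% and violet at 5%. It named teal as the flask with most target, at 65%, within a range of 30% to 92%, a figure it held below what it reckoned for teal “if the enzyme survives”.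

The flasks gave 6.86% in blue, 16.6% in grey, 5.92% in violet and 6.86% in teal, so grey held the most.

    substrate + free enzyme → target + free enzyme, rate k1*[substrate]*[free enzyme]/(1 + ([substrate]/Km1) + ([target]/Kp1)) (9.50 mM, 15.0 mM, k = 600 L mol⁻¹ s⁻¹, Ea = 45.0 kJ mol⁻¹)
    2 free enzyme → spent catalyst (k = 1300 L mol⁻¹ s⁻¹, Ea = 42.0 kJ mol⁻¹)
    free enzyme → unfolded enzyme (k = 3.30 × 10⁻⁶ s⁻¹, Ea = 264 kJ mol⁻¹)
    (constants at 25 °C)

Teal's target came to 686 turnovers per enzyme charged, worth 4.29 min at Sunday's pace, and by 12.5 min teal stood at 6.86% with free enzyme at 0%, unfolded enzyme at 74.1% and spent catalyst at 25.9%. When I took the unfolding step away, teal reached 29.4% instead of 6.86%, the largest single effect on that flask. Violet's neighbour, charged with 0.0025 mM of free enzyme, gave 10.8%, which is 432 turnovers per enzyme against 592 in violet.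

The numbers in the tables are calculated with made-up constants, noise included.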